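**Remark on the chemistry.** C-2 is read from the SMILES as S (O-1 > phenyl > C-3 > H), the configuration of natural pinocembrin. Flavanone numbering (O-1, C-2, C-3, C-4, C-4a, C-5 to C-8, C-8a) is used for these atoms in every intermediate. Shorthand in names: ArD = 2-(benzyloxy)-5-[2-(benzyloxy)benzyl]phenyl (the "dimer" aryl); ArT = 2-(benzyloxy)-5-{2-(benzyloxy)-5-[2-(benzyloxy)benzyl]benzyl}phenyl (the "trimer" aryl). Key numbers: 6 = ArD-CH2Br, 9 = ArT-CH2Br, 12 = keto ester carrying both chains, 18 = chiral pyranone, 20 = penta-O-benzyl ether, 21 = sarmentosumin D.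

## The problem

Sarmentosumin D is (2S)-pinocembrin with a fully substituted ring A: C-6 carries a chain of three 2-hydroxybenzyl units and C-8 a chain of two. Every methylene is ortho to the hydroxyl of the outer ring and para to the hydroxyl of the inner ring. The central difficulty is that C-6 and C-8 of a 5,7-dihydroxyflavanone are almost equivalent nucleophiles, and the two electrophiles differ only by one remote terminal ring. Any aromatic substitution therefore has to tell two near-identical sites apart with two near-identical partners. The same ambiguity returns in a chalcone route as 2'-OH against 6'-OH. The only stereocentre, C-2, is a benzylic ether carbon β to the ketone; it racemises under base through the ring-opened chalcone, and no other stereocentre can control or repair it. The seven phenols are electron-rich, the chain rings are themselves nucleophiles, and 2-hydroxybenzyl groups on a phloroglucinol can migrate under strong acid, so the end game must be close to neutral.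

The feature that the plan exploits is in ring A. Its carbons alternate between oxygen-bearing (C-5, C-7, C-8a) and carbon-bearing (C-4a, C-6, C-8), which is the pattern of a 1,3,5-tricarbonyl chain. One of the three oxygens, O-1 on C-8a, is an ether inside ring C, while 5-O and 7-O are free. C-5 to C-8 therefore map onto a 2,4-disubstituted acetoacetate (ester C-5, α-carbon C-6, ketone C-7, γ-carbon C-8). C-8a and C-4a map onto the β- and α-carbons of a 2,3-dihydro-4H-pyran-4-one that already holds O-1, C-2 with its configuration, C-3 and C-4.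

## Retrosynthesis

**21 to 20.** The five chain O–H bonds are traced back to benzyl ethers. Benzyl ethers survive palladium coupling, hydride, strong base and acid, and leave by neutral hydrogenolysis, which does not touch C-2. Only the chain phenols need protection; 5-OH and 7-OH emerge free from the ring-forming step.

**20 to 12 and 18.** Two bonds of ring A are cut, C-8–C-8a and C-4a–C-5, so that the whole benzene ring is taken apart. Cutting the neighbouring C-6–CH2 and C-8–CH2 bonds would leave the C-6/C-8 question to an aromatic substitution. Cutting the ring instead turns that question into which carbon of an acetoacetate was alkylated. The precursors are much simpler: 18 is a small heterocycle holding the stereocentre, O-1 and a leaving group on C-8a, and 12 is an acyclic keto ester holding both chains. The forward reaction must do three things: the γ-carbanion of 12 must add 1,4 to the vinylogous thioester of 18 and expel methanethiolate, giving 19; C-4a of 19 must then close onto the ester by Claisen condensation; and C-2 must not epimerise.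

**12 to 10, 6 and 9.** The two C–CH2Ar bonds at the γ- and α-carbons of methyl acetoacetate 10 are cut. The dianion alkylates at the γ-carbon (dimer bromide 6, giving 11) and carbonate alkylates at the α-carbon (trimer bromide 9). This long-established site selectivity is where C-8 against C-6 is decided.

**9 to 6 and 2; 6 to 3 and 2; 2 to 1.** Each ArCH2–Ar bond is cut on the aryl side into a benzylic bromide and the arylboronate 2. One iteration (coupling to aldehyde 4 or 7, reduction to alcohol 5 or 8, bromination) adds one protected 2-hydroxybenzyl unit. The ortho/para linkage is fixed by the building blocks, not by the selectivity of a phenol alkylation. The trimer grows from the dimer, so 6 serves both chains.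

**18 to 14 and 15; 14 to 13.** O-1–C-8a is cut (addition–elimination on a ketene dithioacetal) and C-2–C-3 is cut (aldol). The silyloxydiene 14, from commercial 13, adds to benzaldehyde 15 under a chiral titanium catalyst to give 16. Acid frees 17, which closes to 18 with loss of methanethiol. This is the only step that creates the stereocentre.

## Roads not taken

**Alternative 1:** the most obvious route. The C-6–CH2 and C-8–CH2 bonds are cut. (2S)-Pinocembrin A1 is benzylated twice through o-quinone methides generated from 2-(hydroxymethyl)-4-(2-hydroxybenzyl)phenol A2 and its higher homologue A3 with a Lewis acid, by way of the 8-mono adduct A4. The route is short, but C-6 and C-8 are not distinguished, and bis-adducts with the wrong chain on each site are unavoidable. The o-quinone methides also attack the para positions of the chain phenols, which is how the chains grow in nature. Regiochemistry would be obtained by separating near-identical polyphenols and not by design. The chosen plan fixes each chain by an enolate alkylation whose site is not in doubt.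

**Alternative 2:** O-1–C-2 is cut (oxa-Michael) together with the chalcone double bond (Claisen–Schmidt condensation). Acetophenone A5 and benzaldehyde 15 would give chalcone A6. A chalcone isomerase or a chiral base catalyst would then close ring C and set C-2. A6 has two ortho hydroxyls, each flanked by a chain, and the chains differ only at a remote terminus. Closure through either is equally likely, and the wrong one gives the 6/8-transposed isomer. The enzyme pocket is built for unsubstituted chalcones and is unlikely to accept two oligomeric benzyl groups. A5 itself needs the same unsymmetrical double benzylation of a phloroglucinol. The chosen plan never has two free ortho oxygens to choose between, because O-1 is in place before ring A exists.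

**Alternative 3:** the same two aryl–CH2 bonds are cut, but as cross-couplings. 7-O-Protected pinocembrin would be iodinated ortho to the chelated 5-OH to give A7. Negishi coupling with the benzylic zinc reagent A8 (from 9) would follow, then halogenation at C-8 and coupling with A9 (from 6). The site of the first halogenation rests on a subtle directing effect. Both couplings occur at carbons flanked by two oxygen substituents. The organometallic and basic conditions put C-2 at risk. Protection, two halogenations, two couplings and deprotection are all added to the same chain syntheses, so the route is longer and no more certain.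

Key step: step 12

## Route

Step 1
Reactants: 1 2-(benzyloxy)-5-bromobenzaldehyde
Product: 2 2-(benzyloxy)-5-(4,4,5,5-tetramethyl-1,3,2-dioxaborolan-2-yl)benzaldehyde
Conditions: B2pin2, PdCl2(dppf) (3 mol%), KOAc, 1,4-dioxane, 85 °C
Reagents that add atoms: bis(pinacolato)diboron, CC1(C)OB(OC1(C)C)B1OC(C)(C)C(C)(C)O1
Why: Miyaura borylation of an aryl bromide; acetate is too weak a base to start Suzuki homocoupling and the aldehyde is tolerated.

Step 2
Reactants: 3 2-(benzyloxy)benzyl bromide; 2 2-(benzyloxy)-5-(4,4,5,5-tetramethyl-1,3,2-dioxaborolan-2-yl)benzaldehyde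
Product: 4 2-(benzyloxy)-5-[2-(benzyloxy)benzyl]benzaldehyde
Conditions: Pd(PPh3)4 (3 mol%), K2CO3, DME/H2O, 80 °C
Reagents that add atoms: none
Why: Suzuki–Miyaura coupling of a benzylic bromide with an arylboronate gives the diarylmethane; the methylene is ortho to the oxygen of the outer ring and para to that of the inner ring because the building blocks carry these positions.

Step 3
Reactants: 4 2-(benzyloxy)-5-[2-(benzyloxy)benzyl]benzaldehyde
Product: 5 {2-(benzyloxy)-5-[2-(benzyloxy)benzyl]phenyl}methanol
Conditions: NaBH4, MeOH/THF, 0 °C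
Reagents that add atoms: none
Why: Borohydride reduction of an aryl aldehyde; nothing else in the molecule is reducible under these conditions.

Step 4
Reactants: 5 {2-(benzyloxy)-5-[2-(benzyloxy)benzyl]phenyl}methanol
Product: 6 1-(benzyloxy)-4-[2-(benzyloxy)benzyl]-2-(bromomethyl)benzene (ArD-CH2Br)
Conditions: CBr4, PPh3, CH2Cl2, 0 °C
Reagents that add atoms: carbon tetrabromide, BrC(Br)(Br)Br
Why: Appel reaction; the neutral conditions avoid acid-promoted self-alkylation of the electron-rich benzylic bromide.

Step 5
Reactants: 6 1-(benzyloxy)-4-[2-(benzyloxy)benzyl]-2-(bromomethyl)benzene; 2 2-(benzyloxy)-5-(4,4,5,5-tetramethyl-1,3,2-dioxaborolan-2-yl)benzaldehyde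
Product: 7 2-(benzyloxy)-5-{2-(benzyloxy)-5-[2-(benzyloxy)benzyl]benzyl}benzaldehyde
Conditions: Pd(PPh3)4 (3 mol%), K2CO3, DME/H2O, 80 °C
Reagents that add atoms: none
Why: Second benzylic Suzuki–Miyaura coupling, the same reaction as step 2 on the next homologue, adds the third ring with the same linkage.

Step 6
Reactants: 7 2-(benzyloxy)-5-{2-(benzyloxy)-5-[2-(benzyloxy)benzyl]benzyl}benzaldehyde
Product: 8 (2-(benzyloxy)-5-{2-(benzyloxy)-5-[2-(benzyloxy)benzyl]benzyl}phenyl)methanol
Conditions: NaBH4, MeOH/THF, 0 °C
Reagents that add atoms: none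
Why: Borohydride reduction of the aryl aldehyde, as in step 3.

Step 7
Reactants: 8 (2-(benzyloxy)-5-{2-(benzyloxy)-5-[2-(benzyloxy)benzyl]benzyl}phenyl)methanol
Product: 9 1-(benzyloxy)-4-{2-(benzyloxy)-5-[2-(benzyloxy)benzyl]benzyl}-2-(bromomethyl)benzene (ArT-CH2Br)
Conditions: CBr4, PPh3, CH2Cl2, 0 °C
Reagents that add atoms: carbon tetrabromide, BrC(Br)(Br)Br
Why: Appel reaction, as in step 4.

Step 8
Reactants: 10 methyl acetoacetate; 6 1-(benzyloxy)-4-[2-(benzyloxy)benzyl]-2-(bromomethyl)benzene
Product: 11 methyl 5-{2-(benzyloxy)-5-[2-(benzyloxy)benzyl]phenyl}-3-oxopentanoate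
Conditions: LiN(iPr)2 (2.1 equiv), THF, 0 °C; then 6, 0 °C to rt; 1 M HCl quench
Reagents that add atoms: none
Why: γ-Alkylation of the β-keto ester dianion; the terminal carbanion is the more reactive site, so the dimer chain ends on the carbon that becomes C-8.

Step 9
Reactants: 11 methyl 5-{2-(benzyloxy)-5-[2-(benzyloxy)benzyl]phenyl}-3-oxopentanoate; 9 1-(benzyloxy)-4-{2-(benzyloxy)-5-[2-(benzyloxy)benzyl]benzyl}-2-(bromomethyl)benzene
Product: 12 methyl 2-(ArT-methyl)-3-oxo-5-ArD-pentanoate (racemic at C-2 of the ester)
Conditions: K2CO3, acetone, 50 °C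
Reagents that add atoms: none
Why: α-Alkylation of a β-keto ester; carbonate deprotonates only the carbon between the two carbonyls, so the trimer chain ends on the carbon that becomes C-6. The new stereocentre is racemic and is destroyed in step 12.

Step 10
Reactants: 13 4,4-bis(methylsulfanyl)but-3-en-2-one
Product: 14 {[4,4-bis(methylsulfanyl)buta-1,3-dien-2-yl]oxy}trimethylsilane
Conditions: TMSOTf, Et3N, Et2O, 0 °C
Reagents that add atoms: trimethylsilyl trifluoromethanesulfonate, C[Si](C)(C)OS(=O)(=O)C(F)(F)F
Why: Soft enolisation and O-silylation of a methyl ketone; the methyl group is the only enolisable position.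

Step 11
Reactants: 14 {[4,4-bis(methylsulfanyl)buta-1,3-dien-2-yl]oxy}trimethylsilane; 15 benzaldehyde
Product: 18 (2S)-6-(methylsulfanyl)-2-phenyl-2,3-dihydro-4H-pyran-4-one, via silyl aldol 16 (not isolated), via hydroxy enone 17 (not isolated)
Conditions: (S)-BINOL (20 mol%), Ti(OiPr)4 (10 mol%), 4 Å molecular sieves, Et2O, −20 °C; then TFA, CH2Cl2, 0 °C
Reagents that add atoms: none
Why: Catalytic enantioselective Mukaiyama aldol addition of the silyloxydiene through its CH2 terminus (the stepwise hetero-Diels–Alder manifold of heteroatom-substituted silyloxydienes), then acid-promoted 6-endo addition–elimination of the hydroxyl on the ketene dithioacetal carbon with loss of MeSH. The S centre at C-2 is set by the BINOL–titanium catalyst; the (S)-ligand is expected to direct attack to the Si face of benzaldehyde, and the antipodal ligand is used if a first run shows the opposite sense.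

Step 12
Reactants: 12 methyl 2-(ArT-methyl)-3-oxo-5-ArD-pentanoate; 18 (2S)-6-(methylsulfanyl)-2-phenyl-2,3-dihydro-4H-pyran-4-one
Product: 20 (2S)-8-(ArD-methyl)-6-(ArT-methyl)-5,7-dihydroxy-2-phenylchroman-4-one (penta-O-benzyl sarmentosumin D), via pyranone keto ester 19 (not isolated)
Conditions: 12, LiN(iPr)2 (2.1 equiv), THF, −78 to 0 °C; then 18, −78 °C to rt; AcOH quench at −78 °C
Reagents that add atoms: none
Why: Proposed new method: an anionic formal [4+2] benzannulation in which the γ-carbon (C-8) of the dianion of 12 adds to C-8a of the cyclic O,S-ketene acetal 18 and expels methanethiolate to give 19, whose vinylogous enolate (C-8 deprotonated, charge relayed through C-8a=C-4a to O-4) attacks the methyl ester through C-4a; loss of methoxide and two proton shifts then give the phloroglucinol ring. The closest known reaction types are the Staunton–Weinreb annulation (carbanion Michael addition to a 4-alkoxypyranone, Dieckmann closure, loss of the β-leaving group), the addition–elimination of ketone enolates on α-oxo ketene dithioacetals, and the biomimetic Claisen cyclisation of 3,5,7-triketo esters to acylphloroglucinols. Ring A closes by a 6-(enolexo)-exo-trig Claisen condensation; the competing aldol closure of C-6 on C-4 would give an anti-Bredt bicycle and is excluded. No stereocentre is created, and C-2 should be carried through because the C-2–O-1 bond is never broken, the C-3 protons are the least acidic in every anion on the path, and the base is used up as the two phenoxides form before the cold acid quench. The regiochemistry needs no selectivity on an arene, since C-8 is the γ-carbon and C-6 the α-carbon of the keto ester, C-8a is the carbon that already carries O-1, and C-5 is the ester carbon. The selectivities needed are γ- over α-attack of the dianion (normal for β-keto ester dianions), 1,4- over 1,2-addition (favoured for enolate-type nucleophiles on vinylogous thioesters) and loss of thiolate in preference to ring opening (thiolate is the better leaving group, and a ring-opened alkoxide would close again on the same carbon).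

Step 13
Reactants: 20 (2S)-8-(ArD-methyl)-6-(ArT-methyl)-5,7-dihydroxy-2-phenylchroman-4-one
Product: 21 sarmentosumin D, (2S)-5,7-dihydroxy-8-[2-hydroxy-5-(2-hydroxybenzyl)benzyl]-6-{2-hydroxy-5-[2-hydroxy-5-(2-hydroxybenzyl)benzyl]benzyl}-2-phenylchroman-4-one
Conditions: H2 (1 atm), Pd/C (10%), EtOAc/MeOH, rt
Reagents that add atoms: none
Why: Hydrogenolysis of five aryl benzyl ethers under neutral conditions; diarylmethane C–C bonds are inert, and the chelated C-4 ketone and the C-2–O-1 bond of flavanones normally survive this treatment, so C-2 is not touched.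

## Compound list

1 | 2-(benzyloxy)-5-bromobenzaldehyde | O=Cc1cc(Br)ccc1OCc1ccccc1 | starting material
2 | 2-(benzyloxy)-5-(4,4,5,5-tetramethyl-1,3,2-dioxaborolan-2-yl)benzaldehyde | O=Cc1cc(B2OC(C)(C)C(C)(C)O2)ccc1OCc1ccccc1 | intermediate
3 | 2-(benzyloxy)benzyl bromide | BrCc1ccccc1OCc1ccccc1 | starting material
4 | 2-(benzyloxy)-5-[2-(benzyloxy)benzyl]benzaldehyde | O=Cc1cc(Cc2ccccc2OCc2ccccc2)ccc1OCc1ccccc1 | intermediate
5 | {2-(benzyloxy)-5-[2-(benzyloxy)benzyl]phenyl}methanol | OCc1cc(Cc2ccccc2OCc2ccccc2)ccc1OCc1ccccc1 | intermediate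
6 | 1-(benzyloxy)-4-[2-(benzyloxy)benzyl]-2-(bromomethyl)benzene | BrCc1cc(Cc2ccccc2OCc2ccccc2)ccc1OCc1ccccc1 | intermediate
7 | 2-(benzyloxy)-5-{2-(benzyloxy)-5-[2-(benzyloxy)benzyl]benzyl}benzaldehyde | O=Cc1cc(Cc2cc(Cc3ccccc3OCc3ccccc3)ccc2OCc2ccccc2)ccc1OCc1ccccc1 | intermediate
8 | (2-(benzyloxy)-5-{2-(benzyloxy)-5-[2-(benzyloxy)benzyl]benzyl}phenyl)methanol | OCc1cc(Cc2cc(Cc3ccccc3OCc3ccccc3)ccc2OCc2ccccc2)ccc1OCc1ccccc1 | intermediate
9 | 1-(benzyloxy)-4-{2-(benzyloxy)-5-[2-(benzyloxy)benzyl]benzyl}-2-(bromomethyl)benzene | BrCc1cc(Cc2cc(Cc3ccccc3OCc3ccccc3)ccc2OCc2ccccc2)ccc1OCc1ccccc1 | intermediate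
10 | methyl acetoacetate | CC(=O)CC(=O)OC | starting material
11 | methyl 5-{2-(benzyloxy)-5-[2-(benzyloxy)benzyl]phenyl}-3-oxopentanoate | COC(=O)CC(=O)CCc1cc(Cc2ccccc2OCc2ccccc2)ccc1OCc1ccccc1 | intermediate
12 | methyl 2-(2-(benzyloxy)-5-{2-(benzyloxy)-5-[2-(benzyloxy)benzyl]benzyl}benzyl)-5-{2-(benzyloxy)-5-[2-(benzyloxy)benzyl]phenyl}-3-oxopentanoate (racemic) | COC(=O)C(Cc1cc(Cc2cc(Cc3ccccc3OCc3ccccc3)ccc2OCc2ccccc2)ccc1OCc1ccccc1)C(=O)CCc1cc(Cc2ccccc2OCc2ccccc2)ccc1OCc1ccccc1 | intermediate
13 | 4,4-bis(methylsulfanyl)but-3-en-2-one | CC(=O)C=C(SC)SC | starting material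
14 | {[4,4-bis(methylsulfanyl)buta-1,3-dien-2-yl]oxy}trimethylsilane | C=C(O[Si](C)(C)C)C=C(SC)SC | intermediate
15 | benzaldehyde | O=Cc1ccccc1 | starting material
16 | (5S)-1,1-bis(methylsulfanyl)-5-phenyl-5-(trimethylsilyloxy)pent-1-en-3-one | O=C(C[C@@H](c1ccccc1)O[Si](C)(C)C)C=C(SC)SC | intermediate
17 | (5S)-5-hydroxy-1,1-bis(methylsulfanyl)-5-phenylpent-1-en-3-one | O=C(C[C@@H](c1ccccc1)O)C=C(SC)SC | intermediate
18 | (2S)-6-(methylsulfanyl)-2-phenyl-2,3-dihydro-4H-pyran-4-one | O=C1C[C@@H](c2ccccc2)OC(SC)=C1 | intermediate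
19 | methyl 2-(2-(benzyloxy)-5-{2-(benzyloxy)-5-[2-(benzyloxy)benzyl]benzyl}benzyl)-5-{2-(benzyloxy)-5-[2-(benzyloxy)benzyl]phenyl}-3-oxo-4-[(2S)-4-oxo-2-phenyl-3,4-dihydro-2H-pyran-6-yl]pentanoate (mixture of diastereomers at the two chain carbons) | COC(=O)C(Cc1cc(Cc2cc(Cc3ccccc3OCc3ccccc3)ccc2OCc2ccccc2)ccc1OCc1ccccc1)C(=O)C(Cc1cc(Cc2ccccc2OCc2ccccc2)ccc1OCc1ccccc1)C1=CC(=O)C[C@@H](c2ccccc2)O1 | intermediate
20 | (2S)-8-{2-(benzyloxy)-5-[2-(benzyloxy)benzyl]benzyl}-6-(2-(benzyloxy)-5-{2-(benzyloxy)-5-[2-(benzyloxy)benzyl]benzyl}benzyl)-5,7-dihydroxy-2-phenylchroman-4-one | O=C1C[C@@H](c2ccccc2)Oc2c(Cc3cc(Cc4ccccc4OCc4ccccc4)ccc3OCc3ccccc3)c(O)c(Cc3cc(Cc4cc(Cc5ccccc5OCc5ccccc5)ccc4OCc4ccccc4)ccc3OCc3ccccc3)c(O)c21 | intermediate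
21 | sarmentosumin D | O=C1C[C@@H](c2ccccc2)Oc2c(Cc3cc(Cc4ccccc4O)ccc3O)c(O)c(Cc3cc(Cc4cc(Cc5ccccc5O)ccc4O)ccc3O)c(O)c21 | target

## Step count and risks

Total: 13 steps. Longest linear sequence: 10 steps (1 to 2, 4, 5, 6, 7, 8, 9, 12, 20, 21; steps 1 to 7, 9, 12 and 13).

**Step 12 (key step, proposed new method).**
- What may go wrong: proton transfer from C-3 of 18 to the hindered secondary carbanion in place of C–C bond formation; ring opening of the resulting C-3 enolate with loss of material; 1,2-addition at C-4; or slow Claisen closure of the stabilised vinylogous enolate, so that the flavanone stays in base long enough to open to the chalcone and lose configuration at C-2. Should the sequence stop at 19, that compound can be isolated and closed separately.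
- Fallback (known chemistry, from 4 and 7, returning at 21): biomimetic benzylation through o-quinone methides. Aldehyde 4 is debenzylated with BCl3 and pentamethylbenzene at −78 °C to 2-hydroxy-5-(2-hydroxybenzyl)benzaldehyde F1, which is reduced with NaBH4 to 2-(hydroxymethyl)-4-(2-hydroxybenzyl)phenol F2. Aldehyde 7 gives in the same way 2-hydroxy-5-[2-hydroxy-5-(2-hydroxybenzyl)benzyl]benzaldehyde F3 and then 2-(hydroxymethyl)-4-[2-hydroxy-5-(2-hydroxybenzyl)benzyl]phenol F4. Purchased (2S)-pinocembrin F5 is heated with F2 and ZnCl2 in dioxane, and the 8-substituted product (2S)-5,7-dihydroxy-8-[2-hydroxy-5-(2-hydroxybenzyl)benzyl]-2-phenylchroman-4-one F6 is separated from its regioisomer by chromatography. F6 has only C-6 free on ring A and is benzylated there with F4 and ZnCl2 to give 21.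

**Step 11.**
- What may go wrong: poor facial selectivity of the titanium catalyst with a sulfur-substituted diene; attack through the ketene dithioacetal carbon in place of the CH2 terminus; or dehydration of the aldol under TFA before ring closure.
- Fallback (from 15, returning at 17): the stereocentre is set first by an enamine-catalysed aldol and the dithioacetal is built afterwards. Benzaldehyde 15 and acetone with D-proline give (S)-4-hydroxy-4-phenylbutan-2-one F7 (the mirror image of the L-proline reaction). Silylation with TBSCl and imidazole gives (S)-4-(tert-butyldimethylsilyloxy)-4-phenylbutan-2-one F8. Kinetic enolisation with LiN(SiMe3)2 at −78 °C, CS2 and two equivalents of MeI give (S)-5-(tert-butyldimethylsilyloxy)-1,1-bis(methylsulfanyl)-5-phenylpent-1-en-3-one F9. HF·pyridine frees 17, which is closed to 18 with TFA as in step 11.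

**Step 9.**
- What may go wrong: O-alkylation or double alkylation of the keto ester, or slow substitution with the bulky trimer bromide.
- Fallback (from 11 and 7, returning at 12): reductive alkylation. Knoevenagel condensation of 11 with aldehyde 7 (piperidine, AcOH) gives methyl 2-(ArT-methylidene)-3-oxo-5-ArD-pentanoate F10, and conjugate reduction with Hantzsch ester gives 12. Steps 6 and 7 are then not needed.

**Step 5 (and step 2).**
- What may go wrong: hydrolysis or homocoupling of the benzylic bromide, or protodeboronation of 2, faster than cross-coupling.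
- Fallback (from 6 and 1, returning at 7): reversed polarity. Zinc insertion into 6 (Zn, LiCl, THF) gives bromo{2-(benzyloxy)-5-[2-(benzyloxy)benzyl]benzyl}zinc F11, and Negishi coupling with aryl bromide 1 (Pd(PPh3)4) gives 7.

**Step 13.**
- What may go wrong: poisoning of the catalyst by sulfur residues from step 12, or over-reduction at C-4 and hydrogenolysis of the benzylic C-2–O-1 bond on long exposure.
- Fallback (from 20, returning at 21): non-reductive cleavage of the benzyl ethers with BCl3 and pentamethylbenzene in CH2Cl2 at −78 °C. No new compound is made.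

## Further compounds

F1 | step 12 | 2-hydroxy-5-(2-hydroxybenzyl)benzaldehyde | O=Cc1cc(Cc2ccccc2O)ccc1O
F2 | step 12 | 2-(hydroxymethyl)-4-(2-hydroxybenzyl)phenol | OCc1cc(Cc2ccccc2O)ccc1O
F3 | step 12 | 2-hydroxy-5-[2-hydroxy-5-(2-hydroxybenzyl)benzyl]benzaldehyde | O=Cc1cc(Cc2cc(Cc3ccccc3O)ccc2O)ccc1O
F4 | step 12 | 2-(hydroxymethyl)-4-[2-hydroxy-5-(2-hydroxybenzyl)benzyl]phenol | OCc1cc(Cc2cc(Cc3ccccc3O)ccc2O)ccc1O
F5 | step 12 | (2S)-pinocembrin, (2S)-5,7-dihydroxy-2-phenylchroman-4-one (purchased) | O=C1C[C@@H](c2ccccc2)Oc2cc(O)cc(O)c21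
F6 | step 12 | (2S)-5,7-dihydroxy-8-[2-hydroxy-5-(2-hydroxybenzyl)benzyl]-2-phenylchroman-4-one | O=C1C[C@@H](c2ccccc2)Oc2c(Cc3cc(Cc4ccccc4O)ccc3O)c(O)cc(O)c21
F7 | step 11 | (S)-4-hydroxy-4-phenylbutan-2-one | CC(=O)C[C@@H](c1ccccc1)O
F8 | step 11 | (S)-4-(tert-butyldimethylsilyloxy)-4-phenylbutan-2-one | CC(=O)C[C@@H](c1ccccc1)O[Si](C)(C)C(C)(C)C
F9 | step 11 | (S)-5-(tert-butyldimethylsilyloxy)-1,1-bis(methylsulfanyl)-5-phenylpent-1-en-3-one | CSC(SC)=CC(=O)C[C@@H](c1ccccc1)O[Si](C)(C)C(C)(C)C
F10 | step 9 | methyl 2-(2-(benzyloxy)-5-{2-(benzyloxy)-5-[2-(benzyloxy)benzyl]benzyl}benzylidene)-5-{2-(benzyloxy)-5-[2-(benzyloxy)benzyl]phenyl}-3-oxopentanoate (E/Z mixture) | COC(=O)C(=Cc1cc(Cc2cc(Cc3ccccc3OCc3ccccc3)ccc2OCc2ccccc2)ccc1OCc1ccccc1)C(=O)CCc1cc(Cc2ccccc2OCc2ccccc2)ccc1OCc1ccccc1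
F11 | step 5 | bromo{2-(benzyloxy)-5-[2-(benzyloxy)benzyl]benzyl}zinc | Br[Zn]Cc1cc(Cc2ccccc2OCc2ccccc2)ccc1OCc1ccccc1
F0 | step 13 | none | none
A1 | alternative 1 | (2S)-pinocembrin | O=C1C[C@@H](c2ccccc2)Oc2cc(O)cc(O)c21
A2 | alternative 1 | 2-(hydroxymethyl)-4-(2-hydroxybenzyl)phenol | OCc1cc(Cc2ccccc2O)ccc1O
A3 | alternative 1 | 2-(hydroxymethyl)-4-[2-hydroxy-5-(2-hydroxybenzyl)benzyl]phenol | OCc1cc(Cc2cc(Cc3ccccc3O)ccc2O)ccc1O
A4 | alternative 1 | (2S)-5,7-dihydroxy-8-[2-hydroxy-5-(2-hydroxybenzyl)benzyl]-2-phenylchroman-4-one | O=C1C[C@@H](c2ccccc2)Oc2c(Cc3cc(Cc4ccccc4O)ccc3O)c(O)cc(O)c21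
A5 | alternative 2 | 1-[2,4,6-trihydroxy-3-(ArD-methyl)-5-(ArT-methyl)phenyl]ethanone | CC(=O)c1c(O)c(Cc2cc(Cc3ccccc3OCc3ccccc3)ccc2OCc2ccccc2)c(O)c(Cc2cc(Cc3cc(Cc4ccccc4OCc4ccccc4)ccc3OCc3ccccc3)ccc2OCc2ccccc2)c1O
A6 | alternative 2 | (E)-3-phenyl-1-[2,4,6-trihydroxy-3-(ArD-methyl)-5-(ArT-methyl)phenyl]prop-2-en-1-one | O=C(/C=C/c1ccccc1)c1c(O)c(Cc2cc(Cc3ccccc3OCc3ccccc3)ccc2OCc2ccccc2)c(O)c(Cc2cc(Cc3cc(Cc4ccccc4OCc4ccccc4)ccc3OCc3ccccc3)ccc2OCc2ccccc2)c1O
A7 | alternative 3 | (2S)-5-hydroxy-6-iodo-7-(methoxymethoxy)-2-phenylchroman-4-one | O=C1C[C@@H](c2ccccc2)Oc2cc(OCOC)c(I)c(O)c21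
A8 | alternative 3 | bromo(2-(benzyloxy)-5-{2-(benzyloxy)-5-[2-(benzyloxy)benzyl]benzyl}benzyl)zinc | Br[Zn]Cc1cc(Cc2cc(Cc3ccccc3OCc3ccccc3)ccc2OCc2ccccc2)ccc1OCc1ccccc1
A9 | alternative 3 | bromo{2-(benzyloxy)-5-[2-(benzyloxy)benzyl]benzyl}zinc | Br[Zn]Cc1cc(Cc2ccccc2OCc2ccccc2)ccc1OCc1ccccc1
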